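**Retrosynthetic overview**
1. The ten-membered carbocycle is formed last, by ring-closing metathesis at C4=C5 of vinyl lactone 18, and the ring size enforces the Z-alkene.
2. The cis α-methylene-γ-lactone (second-last ring) comes from 15 and acrolein: umpolung allylation forms C6–C7, then lactonisation.
3. Key disconnection is the C8–O bond: a stereoretentive palladium-catalysed isobutyroxylation of a bis-epoxide gives 8-O-isobutyryl and 9-OH in one step.
4. Both epoxides come from catalytic asymmetric C–O formation: Sharpless for C1–C10 (first ring), then iminium catalysis for the transient C8–C9 epoxide.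
5. The carbons come from methallyl Grignard, isoprene monoxide, a C2 ylide, methyl acrylate and acrolein.

Assumption: germacrane numbering (C1–C15) is used for locants. The carbinol centre made in step 5 (C7) is carried as an epimer mixture because step 6 makes it planar.

**Step 1**
Reactants: 1 methallylmagnesium chloride; 2 isoprene monoxide
Product: 3 (2E)-2,6-dimethylhepta-2,6-dien-1-ol
Conditions: CuI (10 mol%), THF, −40 °C to 0 °C; aq NH4Cl
Reagents that add atoms: none
Why: Copper-catalysed SN2' opening of the vinyl epoxide by the Grignard reagent attacks the vinyl terminus and gives mainly the E-trisubstituted allylic alcohol; the minor Z isomer is removed by chromatography.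

**Step 2**
Reactants: 3 (2E)-2,6-dimethylhepta-2,6-dien-1-ol
Product: 4 [(2R,3R)-2-methyl-3-(3-methylbut-3-en-1-yl)oxiran-2-yl]methanol
Conditions: Ti(OiPr)4 (10 mol%), D-(−)-diisopropyl tartrate (12 mol%), tBuOOH, 4 Å molecular sieves, CH2Cl2, −20 °C
Reagents that add atoms: tert-butyl hydroperoxide CC(C)(C)OO
Why: Sharpless asymmetric epoxidation oxidises only the titanium-bound allylic alcohol alkene, and the D-tartrate gives the (2R,3R)-epoxide, which sets C10 and C1.

**Step 3**
Reactants: 4 [(2R,3R)-2-methyl-3-(3-methylbut-3-en-1-yl)oxiran-2-yl]methanol; 5 (triphenylphosphoranylidene)acetaldehyde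
Product: 7 (2E)-3-[(2R,3R)-2-methyl-3-(3-methylbut-3-en-1-yl)oxiran-2-yl]prop-2-enal, via epoxy aldehyde 6 (not isolated)
Conditions: TEMPO (10 mol%), PhI(OAc)2 (1.1 equiv), CH2Cl2, rt; then 5 (1.1 equiv), 40 °C
Reagents that add atoms: none
Why: Oxoammonium oxidation followed by Wittig olefination with a stabilised ylide gives the E-enal and leaves the non-enolisable quaternary epoxide centre untouched.

**Step 4**
Reactants: 7 (2E)-3-[(2R,3R)-2-methyl-3-(3-methylbut-3-en-1-yl)oxiran-2-yl]prop-2-enal
Product: 8 (2S,3S)-3-[(2S,3R)-2-methyl-3-(3-methylbut-3-en-1-yl)oxiran-2-yl]oxirane-2-carbaldehyde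
Conditions: (S)-2-{bis[3,5-bis(trifluoromethyl)phenyl](trimethylsilyloxy)methyl}pyrrolidine (10 mol%), 35% aq H2O2 (1.3 equiv), CH2Cl2, rt
Reagents that add atoms: hydrogen peroxide OO
Why: In this iminium–enamine (Jørgensen–Hayashi) epoxidation only the enal alkene is activated, and the (S)-catalyst shields one face, so the trans C8–C9 epoxide forms under catalyst control and sets both C–O configurations.

**Step 5**
Reactants: 8 (2S,3S)-3-[(2S,3R)-2-methyl-3-(3-methylbut-3-en-1-yl)oxiran-2-yl]oxirane-2-carbaldehyde; 9 methyl acrylate; 10 isobutyric anhydride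
Product: 12 methyl 2-{(isobutyryloxy)[(2R,3S)-3-[(2S,3R)-2-methyl-3-(3-methylbut-3-en-1-yl)oxiran-2-yl]oxiran-2-yl]methyl}prop-2-enoate (C7 epimers), via Baylis-Hillman alcohol 11 (not isolated)
Conditions: 9 (5 equiv), DABCO (0.5 equiv), MeOH, rt; evaporate; 10 (1.3 equiv), Et3N, DMAP (5 mol%), CH2Cl2, 0 °C
Reagents that add atoms: none
Why: The Morita–Baylis–Hillman reaction of an electron-poor, non-enolisable epoxy aldehyde forms C7–C11, and acylation makes the leaving group; the new carbinol configuration does not matter.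

**Step 6**
Reactants: 12 Baylis–Hillman isobutyrate; 13 isobutyric acid
Product: 15 methyl (2E,4R,5S)-5-hydroxy-4-(isobutyryloxy)-2-[(isobutyryloxy)methyl]-5-[(2R,3R)-2-methyl-3-(3-methylbut-3-en-1-yl)oxiran-2-yl]pent-2-enoate, via primary allylic isobutyrate 14 (not isolated)
Conditions: Pd2(dba)3·CHCl3 (2.5 mol%), dppe (6 mol%), 13 (1.3 equiv), THF, 0 °C to rt
Reagents that add atoms: none
Why: Proposed new method: zerovalent palladium first ionises the Baylis–Hillman ester and isobutyrate returns at the unhindered CH2 terminus to give vinyl epoxide 14, whose allylic C8–O bond is then ionised with inversion to a π-allylpalladium/C9-alkoxide zwitterion that 13 protonates and whose hydrogen-bonded isobutyrate attacks anti to palladium at C8 (the other terminus C11 is fully substituted and the C1–C10 epoxide is not allylic), so two inversions give net retention and the syn 8-acyloxy-9-ol with O8 and O9 differentiated in one C–O bond-forming step; the closest known reaction types are the double-inversion substitution of γ,δ-epoxy-α,β-unsaturated esters by boron alkoxides and the palladium-catalysed addition of carboxylic acids to diene monoepoxides, neither of which has been shown for a carboxylic acid on a bis-epoxide or in relay with a Baylis–Hillman ester.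

**Step 7**
Reactants: 15 bis-isobutyrate; 16 acrolein
Product: 18 (1R,2S)-1-[(2S,3S)-2-ethenyl-4-methylidene-5-oxooxolan-3-yl]-2-hydroxy-2-[(2R,3R)-2-methyl-3-(3-methylbut-3-en-1-yl)oxiran-2-yl]ethyl 2-methylpropanoate, via hydroxy ester 17 (not isolated)
Conditions: Pd(PPh3)4 (5 mol%), InI (1.5 equiv), 16 (3 equiv), THF, rt; aq work-up; PPTS (10 mol%), CH2Cl2, rt
Reagents that add atoms: none
Why: In this umpolung allylation the π-allylpalladium from the primary ester is reduced by monovalent indium and adds through a Zimmerman–Traxler chair in which C8 is cis to the CH2–In group, giving the syn adduct and hence the cis-lactone (C6), while A(1,3) strain puts H8 in the alkene plane and the C9-hydroxyl-bound indium delivers acrolein anti to the C8–O bond (C7).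

**Step 8**
Reactants: 18 vinyl lactone
Product: 19 target, (1R,6S,7S,8R,9S,10R)-1,10-epoxy-9-hydroxy-8-isobutyryloxygermacra-4Z,11(13)-dien-12,6-olide
Conditions: second-generation Hoveyda–Grubbs catalyst (15 mol%, slow addition), 1,4-benzoquinone (30 mol%), toluene (0.5 mM), 90 °C
Reagents that add atoms: none
Why: Ring-closing metathesis starts at the monosubstituted vinyl group and closes onto the isopropenyl group; the ten-membered ring accepts the trisubstituted alkene only as the Z isomer, and the electron-poor methylene lactone does not react.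

**Compound list**
1 | methallylmagnesium chloride | C=C(C)C[Mg]Cl | starting material
2 | isoprene monoxide (2-methyl-2-vinyloxirane, racemic) | CC1(C=C)CO1 | starting material
3 | (2E)-2,6-dimethylhepta-2,6-dien-1-ol | C=C(C)CC/C=C(\C)CO | intermediate
4 | [(2R,3R)-2-methyl-3-(3-methylbut-3-en-1-yl)oxiran-2-yl]methanol | OC[C@@]1(C)O[C@@H]1CCC(C)=C | intermediate
5 | (triphenylphosphoranylidene)acetaldehyde | O=CC=P(c1ccccc1)(c1ccccc1)c1ccccc1 | starting material
6 | (2S,3R)-2-methyl-3-(3-methylbut-3-en-1-yl)oxirane-2-carbaldehyde | O=C[C@@]1(C)O[C@@H]1CCC(C)=C | intermediate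
7 | (2E)-3-[(2R,3R)-2-methyl-3-(3-methylbut-3-en-1-yl)oxiran-2-yl]prop-2-enal | O=C/C=C/[C@@]1(C)O[C@@H]1CCC(C)=C | intermediate
8 | (2S,3S)-3-[(2S,3R)-2-methyl-3-(3-methylbut-3-en-1-yl)oxiran-2-yl]oxirane-2-carbaldehyde | O=C[C@H]1O[C@@H]1[C@@]2(C)O[C@@H]2CCC(C)=C | intermediate
9 | methyl acrylate | C=CC(=O)OC | starting material
10 | isobutyric anhydride | CC(C)C(=O)OC(=O)C(C)C | starting material
11 | methyl 2-{hydroxy[(2R,3S)-3-[(2S,3R)-2-methyl-3-(3-methylbut-3-en-1-yl)oxiran-2-yl]oxiran-2-yl]methyl}prop-2-enoate (carbinol epimers) | C=C(C(=O)OC)C(O)[C@H]1O[C@@H]1[C@@]2(C)O[C@@H]2CCC(C)=C | intermediate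
12 | isobutyrate of 11 (carbinol epimers) | C=C(C(=O)OC)C(OC(=O)C(C)C)[C@H]1O[C@@H]1[C@@]2(C)O[C@@H]2CCC(C)=C | intermediate
13 | isobutyric acid | CC(C)C(=O)O | starting material
14 | methyl (2E)-2-[(isobutyryloxy)methyl]-3-[(2R,3S)-3-[(2S,3R)-2-methyl-3-(3-methylbut-3-en-1-yl)oxiran-2-yl]oxiran-2-yl]prop-2-enoate | COC(=O)/C(COC(=O)C(C)C)=C/[C@H]1O[C@@H]1[C@@]2(C)O[C@@H]2CCC(C)=C | intermediate
15 | methyl (2E,4R,5S)-5-hydroxy-4-(isobutyryloxy)-2-[(isobutyryloxy)methyl]-5-[(2R,3R)-2-methyl-3-(3-methylbut-3-en-1-yl)oxiran-2-yl]pent-2-enoate | COC(=O)/C(COC(=O)C(C)C)=C/[C@@H](OC(=O)C(C)C)[C@H](O)[C@@]1(C)O[C@@H]1CCC(C)=C | intermediate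
16 | acrolein | C=CC=O | starting material
17 | methyl (3S,4S)-4-hydroxy-3-{(1R,2S)-2-hydroxy-1-(isobutyryloxy)-2-[(2R,3R)-2-methyl-3-(3-methylbut-3-en-1-yl)oxiran-2-yl]ethyl}-2-methylidenehex-5-enoate | C=C(C(=O)OC)[C@@H]([C@@H](O)C=C)[C@@H](OC(=O)C(C)C)[C@H](O)[C@@]1(C)O[C@@H]1CCC(C)=C | intermediate
18 | (1R,2S)-1-[(2S,3S)-2-ethenyl-4-methylidene-5-oxooxolan-3-yl]-2-hydroxy-2-[(2R,3R)-2-methyl-3-(3-methylbut-3-en-1-yl)oxiran-2-yl]ethyl 2-methylpropanoate | C=C1C(=O)O[C@@H](C=C)[C@H]1[C@@H](OC(=O)C(C)C)[C@H](O)[C@@]2(C)O[C@@H]2CCC(C)=C | intermediate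
19 | CNP0110853.1, (1R,6S,7S,8R,9S,10R)-1,10-epoxy-9-hydroxy-8-isobutyryloxygermacra-4Z,11(13)-dien-12,6-olide | C=C1C(=O)O[C@H]2/C=C(/C)CC[C@H]3O[C@]3(C)[C@@H](O)[C@H](OC(=O)C(C)C)[C@@H]12 | target

**Totals:** 8 steps in all; longest linear sequence 8 steps (from 1 and 2).

**The three steps most likely to fail**

Step 6 (the new method). The risks are isomerisation of the vinyl epoxide to a dienol or ketone, Payne migration of the C9 alkoxide, and re-ionisation of the product. The fallback sets out from 12 and comes back at 15, using known chemistry. DABCO in THF isomerises 12 to the isolated primary ester 14. Zerovalent palladium with boric acid then opens the vinyl epoxide by the established double-inversion hydroxylation to give the syn 4,5-diol F1. Finally 10 with collidine at low temperature acylates the less hindered allylic C8 hydroxyl in preference to the C9 hydroxyl, which sits next to the quaternary C10.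

Step 7. The risks are competing ionisation of the secondary C8 isobutyrate, 1,4-elimination of that ester from the allylindium to give a diene, and the wrong π-face at C7. The fallback sets out from 15 and comes back at 18. It replaces the polar allyl–metal species by a covalent one. Borylation of the primary allylic ester with B2pin2 and Pd2(dba)3 in DMSO gives the allylboronate F2. Heating F2 with 16 in toluene gives a neutral, closed-chair allylboration of the same syn sense, and PPTS then closes the lactone.

Step 8. The risks are slow loading at the hindered allylic vinyl group, dimer formation, and ring strain. The fallback sets out from 15 and comes back at 19. It changes the substrate so that ruthenium is delivered by a relay. Step 7 is run with (2E)-octa-2,7-dienal F3 in place of 16, which gives the relay lactone F4. Metathesis then starts at the remote terminal alkene, expels cyclopentene, places the carbene on C5, and closes onto the isopropenyl group.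

**Further compounds**
F1 | step 6 | methyl (2E,4R,5S)-4,5-dihydroxy-2-[(isobutyryloxy)methyl]-5-[(2R,3R)-2-methyl-3-(3-methylbut-3-en-1-yl)oxiran-2-yl]pent-2-enoate | COC(=O)/C(COC(=O)C(C)C)=C/[C@@H](O)[C@H](O)[C@@]1(C)O[C@@H]1CCC(C)=C
F2 | step 7 | methyl (2E,4R,5S)-5-hydroxy-4-(isobutyryloxy)-5-[(2R,3R)-2-methyl-3-(3-methylbut-3-en-1-yl)oxiran-2-yl]-2-[(4,4,5,5-tetramethyl-1,3,2-dioxaborolan-2-yl)methyl]pent-2-enoate | COC(=O)/C(CB1OC(C)(C)C(C)(C)O1)=C/[C@@H](OC(=O)C(C)C)[C@H](O)[C@@]2(C)O[C@@H]2CCC(C)=C
F3 | step 8 | (2E)-octa-2,7-dienal | O=C/C=C/CCCC=C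
F4 | step 8 | (1R,2S)-1-{(2S,3S)-2-[(1E)-hepta-1,6-dien-1-yl]-4-methylidene-5-oxooxolan-3-yl}-2-hydroxy-2-[(2R,3R)-2-methyl-3-(3-methylbut-3-en-1-yl)oxiran-2-yl]ethyl 2-methylpropanoate | C=C1C(=O)O[C@@H](/C=C/CCCC=C)[C@H]1[C@@H](OC(=O)C(C)C)[C@H](O)[C@@]2(C)O[C@@H]2CCC(C)=C
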